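The route rests on cutting ring A (cyclopentane C10–C14) back to a cyclohexanone, ring A′, in which C1 still sits between C11 and C12. A photochemical Wolff rearrangement of the C11-diazo C1-ketone contracts ring A′ to ring A in one operation, expels C1 as an exocyclic acyl carbon on C11 and sets C11 by convex-face protonation. It exploits that C11 of ring A bears the sp2 carbon C1 while C12 and C13 are bare CH2 groups. The precursor is a cis-decalin from a quinone Diels–Alder reaction that sets C10 and C14 and brings the C15 and C16 oxygens; citronellal supplies C2–C7, and two Ni/Cr couplings (C7–C8, then C1–C2) build ring C.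

Key step: step 13

Numbering used throughout: C1 carries the exocyclic CH2 (C17); C2 = CH(OAc); C3, C4 = CH2; C5 = CH(CH3); C6 = CH2; C7 = CH(OAc); C8=C9 is the ring alkene (C9 carries CH3); C10, C11 = ring CH; C12, C13 = CH2; C14 = C(CH3); C15, C16 = CH(OH). Ring A = C10–C11–C12–C13–C14; ring B = C8–C9–C10–C14–C15–C16; ring C = C1 to C11; ring A′ = C10–C11–C1–C12–C13–C14 (six-membered precursor of ring A). β is the face of the bicyclic core that carries 10-H and 14-CH3 (convex face); α is the opposite face.

Assumption: in steps 3, 9 and 18 the ligand antipode used is in each case the one that gives the configuration drawn; 1, 3 and 12 are taken as commercial.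

Step 1
Reactants: 1 2-methoxy-6-methylphenol
Product: 2 2-methoxy-6-methyl-1,4-benzoquinone
Conditions: Co(salen) [N,N′-bis(salicylidene)ethylenediamine cobalt, divalent cobalt] (5 mol %), O2 (1 atm), DMF, 23 °C
Reagents that add atoms: dioxygen, O=O
Why: Cobalt–salen-catalysed aerobic oxidation of a 2,6-disubstituted phenol to the para-benzoquinone; both ortho positions are blocked, so oxygen enters para, and no stereocentre is formed.

Step 2
Reactants: 3 methyl vinyl ketone
Product: 4 2-(triisopropylsilyloxy)buta-1,3-diene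
Conditions: TIPSOTf, Et3N, Et2O, 0 to 23 °C
Reagents that add atoms: triisopropylsilyl triflate, CC(C)[Si](C(C)C)(C(C)C)OS(=O)(=O)C(F)(F)F
Why: Silyl dienol ether formation, in which soft enolisation of the enone by the silyl triflate and amine gives the cross-conjugated 2-silyloxydiene.

Step 3
Reactants: 2 2-methoxy-6-methyl-1,4-benzoquinone; 4 2-(triisopropylsilyloxy)buta-1,3-diene
Product: 5 cis-fused Diels–Alder adduct (C15 and C9 ketones; 16-OMe; C1 silyl enol ether)
Conditions: BINOL, TiCl2(OiPr)2 (10 mol %; whichever BINOL enantiomer leads to 5), 4 Å MS, CH2Cl2, −30 °C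
Reagents that add atoms: none
Why: Catalytic asymmetric Diels–Alder reaction of a quinone: the methoxy-bearing C16=C8 bond is deactivated so the diene adds across C10=C14, two-point binding of titanium to the C15 carbonyl and the methoxy oxygen makes C10 the electrophilic end that bonds to the CH2 next to the silyloxy carbon (placing C1 between C11 and C12), suprafacial addition fixes 10-H and 14-CH3 cis, and the BINOLate shields one face to set the absolute configuration of C10 and C14.

Step 4
Reactants: 5 cis-fused Diels–Alder adduct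
Product: 7 cis-fused trione (C15 and C16 ketones; C8H=C9(CH3); C1 ketone), via tertiary carbinol 6 (not isolated)
Conditions: MeLi, CeCl3, THF, −78 °C; then 2 M HCl, THF, 23 °C
Reagents that add atoms: methyllithium, [Li]C; water, O
Why: Organocerium 1,2-addition followed by Stork–Danheiser transposition: the non-basic methylcerium reagent should add to the accessible vinylogous-ester carbonyl C9 rather than the C15 carbonyl shielded by quaternary C14, and acid then ionises the tertiary allylic alcohol, adds water at C16 and expels methanol to give the C16 ketone and the C8=C9 bond carrying the new methyl, while the silyl enol ether is hydrolysed to the C1 ketone.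

Step 5
Reactants: 7 cis-fused trione
Product: 8 8-iodo trione
Conditions: I2, pyridine, CH2Cl2, 0 to 23 °C
Reagents that add atoms: iodine, II
Why: α-Iodination of an enone by iodine and pyridine (conjugate addition of pyridine at C9, iodination at C8, elimination); C8 is the only enone α-carbon and the saturated C1 ketone is not iodinated under these conditions.

Step 6
Reactants: 8 8-iodo trione
Product: 9 16α-hydroxy-8-iodo dione (C15 and C1 ketones)
Conditions: NaBH4 (1 equiv), CeCl3·7H2O, MeOH–CH2Cl2, −78 °C
Reagents that add atoms: none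
Why: Luche reduction: the C16 carbonyl, an α-iodo enone carbonyl that is also part of a 1,2-dione, is the most electrophilic and least hindered of the three (C15 is neopentyl, C1 is an ordinary ketone that is slower at −78 °C), and hydride should add from the convex β face away from ring A′ to give the 16α-alcohol.

Step 7
Reactants: 9 16α-hydroxy-8-iodo dione
Product: 10 15β,16α-dihydroxy-8-iodo-1-ketone
Conditions: Me4NBH(OAc)3, AcOH–MeCN, −30 °C
Reagents that add atoms: none
Why: Hydroxyl-directed Saksena–Evans reduction: the boron hydride bound to the C16 oxygen delivers hydride intramolecularly to the α face of the neighbouring C15 ketone, giving the 15β-alcohol trans to 16α-OH, while the C1 ketone has no hydroxyl within reach and is left alone.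

Step 8
Reactants: 10 15β,16α-dihydroxy-8-iodo-1-ketone
Product: 11 15,16-bis(TBS) ether of 10
Conditions: TBSOTf, 2,6-lutidine, CH2Cl2, −78 to 0 °C
Reagents that add atoms: tert-butyldimethylsilyl triflate, CC(C)(C)[Si](C)(C)OS(=O)(=O)C(F)(F)F
Why: Silyl ether formation with a silyl triflate, which is reactive enough for the neopentyl C15 hydroxyl; no stereocentre changes and the ketone is tolerated at low temperature.

Step 9
Reactants: 11 15,16-bis(TBS) ether; 12 (S)-citronellal
Product: 13 (7S)-allylic alcohol from C7–C8 coupling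
Conditions: CrCl2, NiCl2 (2 mol %), N-[2-(4-isopropyl-4,5-dihydrooxazol-2-yl)-6-methylphenyl]methanesulfonamide (enantiomer chosen for the 7S alcohol), Et3N, THF–DMF, 23 °C
Reagents that add atoms: none
Why: Nozaki–Hiyama–Kishi coupling: nickel inserts into the C8–I bond, the alkenyl group passes to chromium and adds only to the aldehyde (the C1 ketone and silyl ethers are inert), and the chromium-bound oxazoline–sulfonamide ligand controls the aldehyde face to give the 7S alcohol, while C5 comes unchanged from citronellal.

Step 10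
Reactants: 13 (7S)-allylic alcohol
Product: 14 7-O-triethylsilyl ether of 13
Conditions: TESOTf, 2,6-lutidine, CH2Cl2, −78 °C
Reagents that add atoms: triethylsilyl triflate, CC[Si](CC)(CC)OS(=O)(=O)C(F)(F)F
Why: Silylation of the allylic C7 alcohol as a triethylsilyl ether, chosen because it can later be removed without touching the two TBS ethers.

Step 11
Reactants: 14 7-O-triethylsilyl ether
Product: 15 (Z)-11-hydroxymethylene ketone
Conditions: NaH, HCO2Et, EtOH (cat.), THF, 0 to 23 °C; aq. HCl work-up
Reagents that add atoms: ethyl formate, CCOC=O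
Why: Claisen formylation under equilibrating conditions: like a 5β-3-keto steroid, the cis-fused ketone enolises toward the ring-fusion side, so the hydroxymethylene group should be installed at C11 and not at C12.

Step 12
Reactants: 15 (Z)-11-hydroxymethylene ketone
Product: 16 11-diazo-1-ketone
Conditions: MsN3, Et3N, CH2Cl2, 0 °C
Reagents that add atoms: methanesulfonyl azide, CS(=O)(=O)N=[N+]=[N-]
Why: Regitz deformylative diazo transfer: the sulfonyl azide adds to the enolate of the α-formyl ketone and the formyl group leaves on the sulfonamide nitrogen, leaving the diazo group at C11.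

Step 13
Reactants: 16 11-diazo-1-ketone
Product: 18 Weinreb amide on the contracted ring A (11-H β; C1 amide on the α face), via ketene 17 (not isolated)
Conditions: hν (Hg lamp, Pyrex, >300 nm), MeNHOMe, THF, 0 °C
Reagents that add atoms: N,O-dimethylhydroxylamine, CNOC
Why: Photochemical Wolff rearrangement: loss of N2 from the diazo ketone, which is locked s-cis in ring A′, is concerted with migration of C12 from C1 to C11 and gives ketene 17, in which the six-membered ring A′ has become the five-membered ring A and C1 is exocyclic. The closest known reaction type is the Wolff ring contraction of cyclic α-diazo ketones used to turn 3-keto steroids into A-nor steroids. Ring A is not closed by a cyclisation; it arises from the 1,2-shift that forms C11–C12 as C1–C12 breaks. N,O-Dimethylhydroxylamine adds to the ketene and the resulting amide enol should be protonated at C11 from the convex β face, which places C1 on the concave α face, cis to C9 and C15, as ring C requires. The step needs rearrangement to outrun carbene insertion and needs a kinetic, non-equilibrated C11 centre; the s-cis cyclic diazo ketone secures the first, and the low temperature, the non-basic amine trap and the slow enolisation of the amide secure the second. C10 and C14 are untouched.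

Step 14
Reactants: 18 Weinreb amide
Product: 19 methyl ketone (C11–C1(=O)–C17H3)
Conditions: MeMgBr, THF, 0 °C
Reagents that add atoms: methylmagnesium bromide, C[Mg]Br
Why: Weinreb ketone synthesis: the chelated tetrahedral adduct stops at the ketone stage and the C11 centre is not enolised under these non-equilibrating conditions.

Step 15
Reactants: 19 methyl ketone
Product: 20 alkenyl triflate (C11–C1(OTf)=C17H2)
Conditions: KHMDS, PhNTf2, THF, −78 °C
Reagents that add atoms: N-phenylbis(trifluoromethanesulfonimide), O=S(=O)(N(c1ccccc1)S(=O)(=O)C(F)(F)F)C(F)(F)F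
Why: Kinetic enol triflate formation: the bulky amide base removes a proton from the methyl group C17 rather than the hindered C11 methine, and O-triflation gives the 1,1-disubstituted alkenyl triflate without touching C11.

Step 16
Reactants: 20 alkenyl triflate
Product: 21 7-alcohol (triethylsilyl group removed)
Conditions: PPTS, MeOH–CH2Cl2, 0 °C
Reagents that add atoms: none
Why: Selective acid-catalysed methanolysis of the secondary triethylsilyl ether, which is far more labile than the two hindered TBS ethers; the alkenyl triflate is stable to it.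

Step 17
Reactants: 21 7-alcohol
Product: 23 C2 aldehyde, via vicinal diol 22 (not isolated)
Conditions: OsO4 (2 mol %), NaIO4, 2,6-lutidine, dioxane–H2O, 23 °C
Reagents that add atoms: osmium tetroxide, O=[Os](=O)(=O)=O; sodium periodate, [Na+].[O-]I(=O)(=O)=O
Why: Johnson–Lemieux cleavage: OsO4 dihydroxylates the exposed trisubstituted side-chain alkene (the tetrasubstituted C8=C9 bond is crowded and the triflate-bearing alkene is electron-poor) and periodate cleaves the diol to the C2 aldehyde.

Step 18
Reactants: 23 C2 aldehyde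
Product: 24 macrocyclic (2R,7S)-diol with ring C closed
Conditions: CrCl2, NiCl2 (5 mol %), N-[2-(4-isopropyl-4,5-dihydrooxazol-2-yl)-6-methylphenyl]methanesulfonamide of the enantiomeric series that gives the 2R product, Et3N, THF–DMF, 2 mM, 23 °C
Reagents that add atoms: none
Why: Intramolecular Nozaki–Hiyama–Kishi reaction at high dilution: the C1 alkenylchromium adds to the C2 aldehyde in an 11-exo-trig closure of ring C, giving the exocyclic methylene and the C2 carbinol directly, with the 2R configuration set by the chromium-bound ligand acting together with the conformation of the forming ring; the free C7 hydroxyl is tolerated.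

Step 19
Reactants: 24 macrocyclic (2R,7S)-diol
Product: 25 2,7-diacetate with 15,16-bis(TBS) ether
Conditions: Ac2O, DMAP, pyridine, 23 °C
Reagents that add atoms: acetic anhydride, CC(=O)OC(C)=O
Why: DMAP-catalysed acylation of the two free allylic alcohols at C2 and C7; the C15 and C16 oxygens are still silylated.

Step 20
Reactants: 25 2,7-diacetate with 15,16-bis(TBS) ether
Product: 26 CNP0286573.1 (target)
Conditions: HF·pyridine, pyridine–THF, 0 to 23 °C
Reagents that add atoms: none
Why: Fluoride-mediated desilylation under acidic, non-basic conditions, so the two acetates should neither cleave nor migrate, releasing the 15β,16α-diol of the target.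

Compound list
1 | 2-methoxy-6-methylphenol | COc1cccc(C)c1O | starting material
2 | 2-methoxy-6-methyl-1,4-benzoquinone | COC1=CC(=O)C=C(C)C1=O | intermediate
3 | methyl vinyl ketone (but-3-en-2-one) | CC(=O)C=C | starting material
4 | 2-(triisopropylsilyloxy)buta-1,3-diene | C=CC(=C)O[Si](C(C)C)(C(C)C)C(C)C | intermediate
5 | cis-fused Diels–Alder adduct, cis-2-methoxy-8a-methyl-6-(triisopropylsilyloxy)-4a,5,8,8a-tetrahydronaphthalene-1,4-dione (C15 and C9 ketones, 16-OMe, C1 silyl enol ether; 10-H and 14-CH3 β) | COC1=CC(=O)[C@@H]2CC(O[Si](C(C)C)(C(C)C)C(C)C)=CC[C@]2(C)C1=O | intermediate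
6 | C9 tertiary carbinol from 5 (9-OH, 9-CH3; C9 configuration immaterial) | COC1=CC(C)(O)[C@@H]2CC(O[Si](C(C)C)(C(C)C)C(C)C)=CC[C@]2(C)C1=O | intermediate
7 | cis-fused trione (C15 and C16 ketones, C8H=C9(CH3), C1 ketone in ring A′) | O=C1C=C(C)[C@@H]2CC(=O)CC[C@]2(C)C1=O | intermediate
8 | 8-iodo trione | O=C1C(I)=C(C)[C@@H]2CC(=O)CC[C@]2(C)C1=O | intermediate
9 | 16α-hydroxy-8-iodo dione (C15 and C1 ketones) | IC1=C(C)[C@@H]2CC(=O)CC[C@]2(C)C(=O)[C@@H]1O | intermediate
10 | 15β,16α-dihydroxy-8-iodo-1-ketone | IC1=C(C)[C@@H]2CC(=O)CC[C@]2(C)[C@@H](O)[C@@H]1O | intermediate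
11 | 15β,16α-bis(tert-butyldimethylsilyl) ether of 10 | IC1=C(C)[C@@H]2CC(=O)CC[C@]2(C)[C@@H](O[Si](C)(C)C(C)(C)C)[C@@H]1O[Si](C)(C)C(C)(C)C | intermediate
12 | (S)-citronellal, (S)-3,7-dimethyloct-6-enal | CC(C)=CCC[C@H](C)CC=O | starting material
13 | (7S)-allylic alcohol: C8 carries C7H(OH)–C6H2–C5(S)H(CH3)–C4H2–C3H2–C2H=C(CH3)2; C1 ketone; 15,16-bis(TBS) | CC(C)=CCC[C@H](C)C[C@H](O)C1=C(C)[C@@H]2CC(=O)CC[C@]2(C)[C@@H](O[Si](C)(C)C(C)(C)C)[C@@H]1O[Si](C)(C)C(C)(C)C | intermediate
14 | 7-O-triethylsilyl ether of 13 | CC(C)=CCC[C@H](C)C[C@H](O[Si](CC)(CC)CC)C1=C(C)[C@@H]2CC(=O)CC[C@]2(C)[C@@H](O[Si](C)(C)C(C)(C)C)[C@@H]1O[Si](C)(C)C(C)(C)C | intermediate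
15 | (Z)-11-hydroxymethylene derivative of 14 | CC(C)=CCC[C@H](C)C[C@H](O[Si](CC)(CC)CC)C1=C(C)[C@@H]2/C(=C/O)C(=O)CC[C@]2(C)[C@@H](O[Si](C)(C)C(C)(C)C)[C@@H]1O[Si](C)(C)C(C)(C)C | intermediate
16 | 11-diazo-1-ketone | CC(C)=CCC[C@H](C)C[C@H](O[Si](CC)(CC)CC)C1=C(C)[C@@H]2C(=[N+]=[N-])C(=O)CC[C@]2(C)[C@@H](O[Si](C)(C)C(C)(C)C)[C@@H]1O[Si](C)(C)C(C)(C)C | intermediate
17 | ketene on the contracted ring A (C11=C1=O) | CC(C)=CCC[C@H](C)C[C@H](O[Si](CC)(CC)CC)C1=C(C)[C@@H]2C(=C=O)CC[C@]2(C)[C@@H](O[Si](C)(C)C(C)(C)C)[C@@H]1O[Si](C)(C)C(C)(C)C | intermediate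
18 | Weinreb amide: ring A cyclopentane, 11-H β, C1(=O)N(OCH3)CH3 on C11 (α face) | CC(C)=CCC[C@H](C)C[C@H](O[Si](CC)(CC)CC)C1=C(C)[C@@H]2[C@H](C(=O)N(C)OC)CC[C@]2(C)[C@@H](O[Si](C)(C)C(C)(C)C)[C@@H]1O[Si](C)(C)C(C)(C)C | intermediate
19 | methyl ketone (C11–C1(=O)–C17H3) | CC(C)=CCC[C@H](C)C[C@H](O[Si](CC)(CC)CC)C1=C(C)[C@@H]2[C@H](C(C)=O)CC[C@]2(C)[C@@H](O[Si](C)(C)C(C)(C)C)[C@@H]1O[Si](C)(C)C(C)(C)C | intermediate
20 | alkenyl triflate (C11–C1(OTf)=C17H2) | CC(C)=CCC[C@H](C)C[C@H](O[Si](CC)(CC)CC)C1=C(C)[C@@H]2[C@H](C(=C)OS(=O)(=O)C(F)(F)F)CC[C@]2(C)[C@@H](O[Si](C)(C)C(C)(C)C)[C@@H]1O[Si](C)(C)C(C)(C)C | intermediate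
21 | 7-alcohol of 20 (triethylsilyl group removed) | CC(C)=CCC[C@H](C)C[C@H](O)C1=C(C)[C@@H]2[C@H](C(=C)OS(=O)(=O)C(F)(F)F)CC[C@]2(C)[C@@H](O[Si](C)(C)C(C)(C)C)[C@@H]1O[Si](C)(C)C(C)(C)C | intermediate
22 | vicinal diol from the side-chain alkene (C2–OH and C(CH3)2–OH; C2 configuration immaterial) | CC(C)(O)C(O)CC[C@H](C)C[C@H](O)C1=C(C)[C@@H]2[C@H](C(=C)OS(=O)(=O)C(F)(F)F)CC[C@]2(C)[C@@H](O[Si](C)(C)C(C)(C)C)[C@@H]1O[Si](C)(C)C(C)(C)C | intermediate
23 | C2 aldehyde (7-OH, C1 alkenyl triflate, 15,16-bis(TBS)) | O=CCC[C@H](C)C[C@H](O)C1=C(C)[C@@H]2[C@H](C(=C)OS(=O)(=O)C(F)(F)F)CC[C@]2(C)[C@@H](O[Si](C)(C)C(C)(C)C)[C@@H]1O[Si](C)(C)C(C)(C)C | intermediate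
24 | macrocyclic (2R,7S)-diol, ring C closed, exocyclic C1=C17H2, 15,16-bis(TBS) | C=C1[C@H](O)CC[C@H](C)C[C@H](O)C2=C(C)[C@@H]3[C@H]1CC[C@]3(C)[C@@H](O[Si](C)(C)C(C)(C)C)[C@@H]2O[Si](C)(C)C(C)(C)C | intermediate
25 | (2R,7S)-diacetate, 15,16-bis(TBS) | C=C1[C@H](OC(C)=O)CC[C@H](C)C[C@H](OC(C)=O)C2=C(C)[C@@H]3[C@H]1CC[C@]3(C)[C@@H](O[Si](C)(C)C(C)(C)C)[C@@H]2O[Si](C)(C)C(C)(C)C | intermediate
26 | CNP0286573.1: (2R,5S,7S)-2,7-diacetate with 15β,16α-diol, cis-fused rings A and B, 11-H β | C=C1[C@H](OC(C)=O)CC[C@H](C)C[C@H](OC(C)=O)C2=C(C)[C@@H]3[C@H]1CC[C@]3(C)[C@@H](O)[C@@H]2O | target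

Total step count: 20. Longest linear sequence: 19 steps (1 → 2 → 5 → … → 26; step 2 is a one-step side branch).

Steps most likely to fail

Step 13 (key step). After loss of nitrogen the system may leak into carbene pathways (1,2-hydrogen shift from C10 or C12, insertion into solvent) instead of the concerted 1,2-shift, and protonation of the ketene–amine adduct may not be selective for the β face. The fallback sets out from 15 and comes back at 18. The α-hydroxymethylene ketone 15 is treated with 30% H2O2 in tert-butanol (oxidative ring contraction of α-formyl ketones: epoxidation of the enol, acyl shift that moves C12 to C11, loss of the formyl carbon as formic acid), which should give the ring-contracted C11 carboxylic acid F1. The acid is coupled with N,O-dimethylhydroxylamine (1-ethyl-3-(3-dimethylaminopropyl)carbodiimide, CH2Cl2) to give 18. If C11 is formed as a mixture, the lithium enolate of 18 is reprotonated kinetically from the β face.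

Step 18. Intermolecular coupling and protonation of the alkenylchromium may compete with closure of the strained eleven-membered ring, and the aldehyde face may be poorly differentiated. The fallback sets out from 20 and comes back at 24. LDA (THF, −78 °C) eliminates triflate from 20 to give the C11 ethynyl compound F2. Johnson–Lemieux cleavage as in step 17 gives the ynal F3. Nickel-catalysed reductive alkyne–aldehyde macrocyclisation (Ni(cod)2, zerovalent nickel, with 1,3-bis(2,6-diisopropylphenyl)imidazol-2-ylidene and Et3SiH, THF, high dilution) joins the internal alkyne carbon C1 to C2 and should give the exocyclic-methylene macrocycle as its 2,7-bis(triethylsilyl) ether F4. PPTS in methanol removes both triethylsilyl groups to give 24.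

Step 3. The Lewis acid may bind the more basic C9 carbonyl, which would reverse the orientation of the diene, or the enantioselectivity may be low. The fallback sets out from 2 (with 4) and comes back at 9. The uncatalysed cycloaddition (toluene, 80 °C) is governed by the C15 carbonyl and should give racemic 5 with the needed orientation. The racemate is carried through steps 4–6 and racemic 9 is resolved by lipase-catalysed acylation (Candida antarctica lipase B, vinyl acetate, MTBE). The 16-O-acetate of the wanted antipode F5 is separated and returned to 9 by methanolysis (K2CO3, MeOH, 0 °C); if the wanted antipode is the slow-reacting one, it is recovered directly as 9.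

Further compounds
F1 | step 13 | ring-contracted C11 carboxylic acid (C1 = CO2H; 7-O-triethylsilyl, 15,16-bis(TBS)) | CC(C)=CCC[C@H](C)C[C@H](O[Si](CC)(CC)CC)C1=C(C)[C@@H]2[C@H](C(=O)O)CC[C@]2(C)[C@@H](O[Si](C)(C)C(C)(C)C)[C@@H]1O[Si](C)(C)C(C)(C)C
F2 | step 18 | C11 ethynyl compound (C1≡C17H; 7-O-triethylsilyl, 15,16-bis(TBS)) | CC(C)=CCC[C@H](C)C[C@H](O[Si](CC)(CC)CC)C1=C(C)[C@@H]2[C@H](C#C)CC[C@]2(C)[C@@H](O[Si](C)(C)C(C)(C)C)[C@@H]1O[Si](C)(C)C(C)(C)C
F3 | step 18 | ynal (C2 aldehyde, C11 ethynyl; 7-O-triethylsilyl, 15,16-bis(TBS)) | O=CCC[C@H](C)C[C@H](O[Si](CC)(CC)CC)C1=C(C)[C@@H]2[C@H](C#C)CC[C@]2(C)[C@@H](O[Si](C)(C)C(C)(C)C)[C@@H]1O[Si](C)(C)C(C)(C)C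
F4 | step 18 | macrocycle as 2,7-bis(triethylsilyl) ether, 15,16-bis(TBS) | C=C1[C@H](O[Si](CC)(CC)CC)CC[C@H](C)C[C@H](O[Si](CC)(CC)CC)C2=C(C)[C@@H]3[C@H]1CC[C@]3(C)[C@@H](O[Si](C)(C)C(C)(C)C)[C@@H]2O[Si](C)(C)C(C)(C)C
F5 | step 3 | 16-O-acetate of 9 | IC1=C(C)[C@@H]2CC(=O)CC[C@]2(C)C(=O)[C@@H]1OC(C)=O
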